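**Retrosynthetic overview**

1. Locants (drimane type): ring A = C1–C5 and C10 (C3–O, C4 gem-dimethyl, C10 methyl); ring B = C5–C10 (C5=C6, C8=C12H2, C9–C11H2OAr). The last disconnections are the C3–O ester (3-hydroxy-3-methylbutanoic acid) and the C11–O aryl ether (umbelliferone).
2. C9–C11 and the C8 exocyclic methylene come from anti-SE2' hydroxymethylation of a ring-B allylsilane (C9=C8–C12H2SiMe3), with CH2O entering anti to the C10 methyl.
3. Rings A and B form together by an intramolecular [4+2] of an acyclic dienyne (alkyne C5≡C6 + diene C7=C8–C9=C10), which makes the ring-fusion bond C5–C10 and C6–C7. The enabling feature: ring B, with C5=C6, quaternary C10 and the sp2 carbon C8 two atoms from C6, is a masked cyclohexa-1,4-diene (C5=C6 / C8=C9), the retron of an alkyne–diene cycloaddition.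
4. Dienyne: C3–C4 by an asymmetric Mukaiyama aldol (sets C3, the only stereocentre brought in), C5≡C6 by Ohira–Bestmann homologation, C8–C9 and C10–CH3 by carboalumination/cross-coupling of pent-4-yn-1-ol.
5. Ring order: A and B in one step from an acyclic precursor; the coumarin is bought and attached afterwards.

Key step: step 8

Remark: names of the bicyclic compounds use naphthalene numbering with C1 = gem-dimethyl carbon, C2 = oxygenated carbon, C4a = methyl-bearing ring-fusion carbon, C5 = carbon bearing the CH2O group (these are drimane C4, C3, C10 and C9). The target is then (2S,4aR,5R): the C2 oxygen cis to the C4a methyl, the C5 CH2OAr group trans to it.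

**Route**

Step 1
Reactants: 1 pent-4-yn-1-ol; 2 (2-bromoprop-2-en-1-yl)trimethylsilane
Product: 4 (4E)-4-methyl-6-methylidene-7-(trimethylsilyl)hept-4-en-1-ol, via alkenylalane 3 (not isolated)
Conditions: Me3Al (3 equiv), Cp2ZrCl2 (0.25 equiv), CH2Cl2, 0 °C→rt; volatiles removed; then 2, ZnCl2, Pd(PPh3)4 (5 mol %), THF, rt→45 °C; aq. Rochelle salt
Reagents that add atoms: trimethylaluminium, C[Al](C)C
Why: Zr-catalysed syn-carboalumination (Negishi) puts CH3 on the internal alkyne carbon cis to aluminium, and the Pd/Zn-mediated alkenyl–alkenyl Negishi coupling proceeds with retention, so the (E)-diene with the chain on the outer diene position should result.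

Step 2
Reactants: 4 (4E)-4-methyl-6-methylidene-7-(trimethylsilyl)hept-4-en-1-ol
Product: 5 (4E)-4-methyl-6-methylidene-7-(trimethylsilyl)hept-4-enal
Conditions: Dess–Martin periodinane, NaHCO3, CH2Cl2, 0 °C→rt
Reagents that add atoms: none
Why: Dess–Martin oxidation of a primary alcohol under buffered conditions that should leave the acid-sensitive 2-(silylmethyl)diene untouched.

Step 3
Reactants: 5 (4E)-4-methyl-6-methylidene-7-(trimethylsilyl)hept-4-enal; 6 1-methoxy-2-methyl-1-(trimethylsilyloxy)prop-1-ene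
Product: 7 methyl (3S,6E)-3-hydroxy-2,2,6-trimethyl-8-methylidene-9-(trimethylsilyl)non-6-enoate
Conditions: N-Ts-D-valine, BH3·THF (1 equiv each), CH2Cl2, 0 °C→rt; then 5 and 6, −78 °C; pH 7 buffer
Reagents that add atoms: none
Why: Kiyooka-type asymmetric Mukaiyama aldol, in which the valine-derived oxazaborolidinone activates the aldehyde and shields one face; the D-valine series is chosen as the one expected to give the (3S)-β-hydroxy-α,α-dimethyl ester from unbranched aldehydes, and the ketene acetal is far more nucleophilic than the allylsilane.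

Step 4
Reactants: 7 methyl (3S,6E)-3-hydroxy-2,2,6-trimethyl-8-methylidene-9-(trimethylsilyl)non-6-enoate
Product: 8 methyl (3S,6E)-3-[(tert-butyldimethylsilyl)oxy]-2,2,6-trimethyl-8-methylidene-9-(trimethylsilyl)non-6-enoate
Conditions: TBSOTf, 2,6-lutidine, CH2Cl2, −78→0 °C
Reagents that add atoms: tert-butyldimethylsilyl trifluoromethanesulfonate, CC(C)(C)[Si](C)(C)OS(=O)(=O)C(F)(F)F
Why: Silylation of a hindered secondary alcohol with the silyl triflate; excess lutidine keeps the medium non-acidic, so the allylsilane should survive.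

Step 5
Reactants: 8 methyl (3S,6E)-3-[(tert-butyldimethylsilyl)oxy]-2,2,6-trimethyl-8-methylidene-9-(trimethylsilyl)non-6-enoate
Product: 9 (3S,6E)-3-[(tert-butyldimethylsilyl)oxy]-2,2,6-trimethyl-8-methylidene-9-(trimethylsilyl)non-6-en-1-ol
Conditions: DIBAL-H (2.5 equiv), CH2Cl2, −78→0 °C; aq. Rochelle salt
Reagents that add atoms: none
Why: DIBAL-H reduction of the α,α-disubstituted ester to the primary alcohol; the diene, silyl ether and allylsilane are inert to the hydride at low temperature.

Step 6
Reactants: 9 (3S,6E)-3-[(tert-butyldimethylsilyl)oxy]-2,2,6-trimethyl-8-methylidene-9-(trimethylsilyl)non-6-en-1-ol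
Product: 10 (3S,6E)-3-[(tert-butyldimethylsilyl)oxy]-2,2,6-trimethyl-8-methylidene-9-(trimethylsilyl)non-6-enal
Conditions: Dess–Martin periodinane, NaHCO3, CH2Cl2, 0 °C→rt
Reagents that add atoms: none
Why: Dess–Martin oxidation to a non-enolisable neopentylic aldehyde; C3 cannot epimerise.

Step 7
Reactants: 10 (3S,6E)-3-[(tert-butyldimethylsilyl)oxy]-2,2,6-trimethyl-8-methylidene-9-(trimethylsilyl)non-6-enal
Product: 11 (4S,7E)-4-[(tert-butyldimethylsilyl)oxy]-3,3,7-trimethyl-9-methylidene-10-(trimethylsilyl)dec-7-en-1-yne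
Conditions: dimethyl (1-diazo-2-oxopropyl)phosphonate, K2CO3, MeOH, 0 °C→rt
Reagents that add atoms: dimethyl (1-diazo-2-oxopropyl)phosphonate, CC(=O)C(=[N+]=[N-])P(=O)(OC)OC
Why: Ohira–Bestmann (Seyferth–Gilbert) homologation, which works well on non-enolisable aldehydes and under mild base leaves both silyl groups in place.

Step 8
Reactants: 11 (4S,7E)-4-[(tert-butyldimethylsilyl)oxy]-3,3,7-trimethyl-9-methylidene-10-(trimethylsilyl)dec-7-en-1-yne
Product: 12 (2S,4aR)-2-[(tert-butyldimethylsilyl)oxy]-1,1,4a-trimethyl-6-[(trimethylsilyl)methyl]-1,2,3,4,4a,7-hexahydronaphthalene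
Conditions: [Rh(coe)2Cl]2 (5 mol %), P[OCH(CF3)2]3 (20 mol %), degassed THF (0.01 M), 25→60 °C
Reagents that add atoms: none
Why: Rh(I) binds the alkyne and the s-cis diene, oxidative cyclisation joins the internal alkyne carbon C5 to the diene terminus C10 to give a vinyl/η3-allyl rhodacycle, and reductive elimination joins C6 to C7, so the net change is the [4+2] addition of an unactivated alkyne to a diene, giving the cyclohexa-1,4-diene (C5=C6 and C8=C9) directly. The closest known reaction type is the Rh(I)- and Ni(0)-catalysed intramolecular [4+2] cycloaddition of unactivated dienynes, the metal-catalysed counterpart of the thermal intramolecular Diels–Alder reaction of a diene with a tethered alkyne. Ring A closes as the six-membered ring spanned by the four-carbon tether C1–C4 when C5–C10 forms, and ring B closes as the cycloadduct ring when C6–C7 forms. The only new stereocentre, C10, is controlled by C3: the tether should fold chair-like with the C3 silyloxy group equatorial, and because C9 must lie almost in the plane of the C5=C6 bond the C10 methyl is forced axial on ring A, that is cis to the silyloxy group (2S,4aR). Regiochemistry is fixed by the tether (a fused, not a bridged, bicycle), the (E)-geometry from step 1 places the tether on the outer diene position, and the gem-dimethyl group at C4 compresses the tether so that ring closure should outrun alkyne oligomerisation. The C10 epimer, should it form, is a diastereomer and would be removed by chromatography.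

Step 9
Reactants: 12 (2S,4aR)-2-[(tert-butyldimethylsilyl)oxy]-1,1,4a-trimethyl-6-[(trimethylsilyl)methyl]-1,2,3,4,4a,7-hexahydronaphthalene
Product: 13 (2S,4aR,5R)-2-[(tert-butyldimethylsilyl)oxy]-5-(hydroxymethyl)-1,1,4a-trimethyl-6-methylidene-1,2,3,4,4a,5,6,7-octahydronaphthalene
Conditions: (CH2O)n (1.2 equiv), Me2AlCl (2 equiv), CH2Cl2, −78→−20 °C; aq. Rochelle salt
Reagents that add atoms: formaldehyde (from paraformaldehyde), C=O
Why: Hosomi–Sakurai (anti-SE2') hydroxymethylation, in which CH2O·Me2AlCl attacks C9 (γ to silicon) on the face opposite the pseudo-axial C10 methyl and loss of silicon from the β-silyl cation gives the C8 exocyclic methylene, so C9 is set with CH2OH trans to the angular methyl while Me2AlCl scavenges protons.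

Step 10
Reactants: 13 (2S,4aR,5R)-2-[(tert-butyldimethylsilyl)oxy]-5-(hydroxymethyl)-1,1,4a-trimethyl-6-methylidene-1,2,3,4,4a,5,6,7-octahydronaphthalene; 14 7-hydroxy-2H-chromen-2-one (umbelliferone)
Product: 15 7-{[(2S,4aR,5R)-2-[(tert-butyldimethylsilyl)oxy]-1,1,4a-trimethyl-6-methylidene-1,2,3,4,4a,5,6,7-octahydronaphthalen-5-yl]methoxy}-2H-chromen-2-one
Conditions: PPh3, DIAD, THF, 0 °C→rt
Reagents that add atoms: none
Why: Mitsunobu etherification of a primary alcohol with an acidic phenol (pKa about 8); no stereocentre is involved and the alkenes and silyl ether are inert.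

Step 11
Reactants: 15 7-{[(2S,4aR,5R)-2-[(tert-butyldimethylsilyl)oxy]-1,1,4a-trimethyl-6-methylidene-1,2,3,4,4a,5,6,7-octahydronaphthalen-5-yl]methoxy}-2H-chromen-2-one
Product: 16 7-{[(2S,4aR,5R)-2-hydroxy-1,1,4a-trimethyl-6-methylidene-1,2,3,4,4a,5,6,7-octahydronaphthalen-5-yl]methoxy}-2H-chromen-2-one
Conditions: HF·pyridine, pyridine, THF, 0 °C→rt
Reagents that add atoms: none
Why: Fluoride-driven cleavage of the Si–O bond under buffered conditions that the coumarin lactone, the aryl ether and the skipped diene should tolerate.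

Step 12
Reactants: 16 7-{[(2S,4aR,5R)-2-hydroxy-1,1,4a-trimethyl-6-methylidene-1,2,3,4,4a,5,6,7-octahydronaphthalen-5-yl]methoxy}-2H-chromen-2-one; 17 3-hydroxy-3-methylbutanoic acid
Product: 18 (2S,4aR,5R)-1,1,4a-trimethyl-6-methylidene-5-{[(2-oxo-2H-chromen-7-yl)oxy]methyl}-1,2,3,4,4a,5,6,7-octahydronaphthalen-2-yl 3-hydroxy-3-methylbutanoate (CNP0300349.1)
Conditions: DCC (1.5 equiv), DMAP (0.3 equiv), CH2Cl2, 0 °C→rt
Reagents that add atoms: none
Why: Steglich esterification through the acylpyridinium ion; the secondary equatorial hydroxyl is the only acylable alcohol in 16 and the tertiary hydroxyl of the acid should not compete.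

**Compound list**

1 | pent-4-yn-1-ol | C#CCCCO | starting material
2 | (2-bromoprop-2-en-1-yl)trimethylsilane | C=C(Br)C[Si](C)(C)C | starting material
3 | (E)-alkenylalane, [5-(dimethylalumanyloxy)-2-methylpent-1-en-1-yl]dimethylalumane | C[Al](C)OCCC/C(C)=C/[Al](C)C | intermediate
4 | (4E)-4-methyl-6-methylidene-7-(trimethylsilyl)hept-4-en-1-ol | OCCC/C(C)=C/C(=C)C[Si](C)(C)C | intermediate
5 | (4E)-4-methyl-6-methylidene-7-(trimethylsilyl)hept-4-enal | O=CCC/C(C)=C/C(=C)C[Si](C)(C)C | intermediate
6 | 1-methoxy-2-methyl-1-(trimethylsilyloxy)prop-1-ene | COC(O[Si](C)(C)C)=C(C)C | starting material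
7 | methyl (3S,6E)-3-hydroxy-2,2,6-trimethyl-8-methylidene-9-(trimethylsilyl)non-6-enoate | COC(=O)C(C)(C)[C@@H](O)CC/C(C)=C/C(=C)C[Si](C)(C)C | intermediate
8 | methyl (3S,6E)-3-[(tert-butyldimethylsilyl)oxy]-2,2,6-trimethyl-8-methylidene-9-(trimethylsilyl)non-6-enoate | COC(=O)C(C)(C)[C@@H](O[Si](C)(C)C(C)(C)C)CC/C(C)=C/C(=C)C[Si](C)(C)C | intermediate
9 | (3S,6E)-3-[(tert-butyldimethylsilyl)oxy]-2,2,6-trimethyl-8-methylidene-9-(trimethylsilyl)non-6-en-1-ol | OCC(C)(C)[C@@H](O[Si](C)(C)C(C)(C)C)CC/C(C)=C/C(=C)C[Si](C)(C)C | intermediate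
10 | (3S,6E)-3-[(tert-butyldimethylsilyl)oxy]-2,2,6-trimethyl-8-methylidene-9-(trimethylsilyl)non-6-enal | O=CC(C)(C)[C@@H](O[Si](C)(C)C(C)(C)C)CC/C(C)=C/C(=C)C[Si](C)(C)C | intermediate
11 | (4S,7E)-4-[(tert-butyldimethylsilyl)oxy]-3,3,7-trimethyl-9-methylidene-10-(trimethylsilyl)dec-7-en-1-yne | C#CC(C)(C)[C@@H](O[Si](C)(C)C(C)(C)C)CC/C(C)=C/C(=C)C[Si](C)(C)C | intermediate
12 | (2S,4aR)-2-[(tert-butyldimethylsilyl)oxy]-1,1,4a-trimethyl-6-[(trimethylsilyl)methyl]-1,2,3,4,4a,7-hexahydronaphthalene | C[Si](C)(C)CC1=C[C@@]2(C)CC[C@H](O[Si](C)(C)C(C)(C)C)C(C)(C)C2=CC1 | intermediate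
13 | (2S,4aR,5R)-2-[(tert-butyldimethylsilyl)oxy]-5-(hydroxymethyl)-1,1,4a-trimethyl-6-methylidene-1,2,3,4,4a,5,6,7-octahydronaphthalene | C=C1CC=C2C(C)(C)[C@@H](O[Si](C)(C)C(C)(C)C)CC[C@]2(C)[C@@H]1CO | intermediate
14 | 7-hydroxy-2H-chromen-2-one (umbelliferone) | Oc1ccc2ccc(=O)oc2c1 | starting material
15 | 7-{[(2S,4aR,5R)-2-[(tert-butyldimethylsilyl)oxy]-1,1,4a-trimethyl-6-methylidene-1,2,3,4,4a,5,6,7-octahydronaphthalen-5-yl]methoxy}-2H-chromen-2-one | C=C1CC=C2C(C)(C)[C@@H](O[Si](C)(C)C(C)(C)C)CC[C@]2(C)[C@@H]1COc1ccc2ccc(=O)oc2c1 | intermediate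
16 | 7-{[(2S,4aR,5R)-2-hydroxy-1,1,4a-trimethyl-6-methylidene-1,2,3,4,4a,5,6,7-octahydronaphthalen-5-yl]methoxy}-2H-chromen-2-one | C=C1CC=C2C(C)(C)[C@@H](O)CC[C@]2(C)[C@@H]1COc1ccc2ccc(=O)oc2c1 | intermediate
17 | 3-hydroxy-3-methylbutanoic acid | CC(C)(O)CC(=O)O | starting material
18 | (2S,4aR,5R)-1,1,4a-trimethyl-6-methylidene-5-{[(2-oxo-2H-chromen-7-yl)oxy]methyl}-1,2,3,4,4a,5,6,7-octahydronaphthalen-2-yl 3-hydroxy-3-methylbutanoate | C=C1CC=C2C(C)(C)[C@@H](OC(=O)CC(C)(C)O)CC[C@]2(C)[C@@H]1COc1ccc2ccc(=O)oc2c1 | target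

**Step count and risks**

Total step count: 12. Longest linear sequence: 12 steps (1 → 18); compounds 2, 6, 14 and 17 are bought.

Steps most likely to fail:

Step 8. The oxidative cyclisation has to join a tert-alkyl-substituted alkyne carbon to a fully substituted diene terminus, so ring closure may stall while alkyne oligomerisation or diene isomerisation takes over. Facial discrimination by the remote C3 silyloxy group may also be weak, because the neighbouring gem-dimethyl group erodes its equatorial preference; this costs material but not purity, since the C10 epimer is a separable diastereomer. Fallback (activated thermal cycloaddition with a traceless activating group): setting out from 11, deprotonation with n-BuLi and formylation with DMF should give the ynal (5S,8E)-5-[(tert-butyldimethylsilyl)oxy]-4,4,8-trimethyl-10-methylidene-11-(trimethylsilyl)undec-8-en-2-ynal F1. Heating in toluene (about 110 °C) should bring about the intramolecular Diels–Alder reaction of the ynal to the bicyclic dienal (2S,4aR)-2-[(tert-butyldimethylsilyl)oxy]-1,1,4a-trimethyl-6-[(trimethylsilyl)methyl]-1,2,3,4,4a,7-hexahydronaphthalene-8-carbaldehyde F2. Tsuji–Wilkinson decarbonylation with stoichiometric RhCl(PPh3)3 in hot toluene then removes the formyl group with retention of the C5=C6 position and comes back to the route at 12.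

Step 9. The exocyclic 1,1-disubstituted alkene of the product and the C5=C6 alkene are themselves ene partners for CH2O·Me2AlCl, so over-hydroxymethylation may occur. Adventitious HCl may instead protodesilylate 12 without C–C bond formation. Fallback (C11 brought in at the aldehyde oxidation level with an electrophile that does not engage simple alkenes): setting out from 12, a Hosomi–Sakurai reaction with HC(OMe)3 and catalytic TMSOTf in CH2Cl2 at −78 °C should give the dimethyl acetal (2S,4aR,5R)-2-[(tert-butyldimethylsilyl)oxy]-5-(dimethoxymethyl)-1,1,4a-trimethyl-6-methylidene-1,2,3,4,4a,5,6,7-octahydronaphthalene F3, with the same anti-to-methyl facial preference. Mild hydrolysis (PPTS, acetone/H2O) should give the aldehyde (2S,4aR,5R)-2-[(tert-butyldimethylsilyl)oxy]-1,1,4a-trimethyl-6-methylidene-1,2,3,4,4a,5,6,7-octahydronaphthalene-5-carbaldehyde F4, which is reduced at once (NaBH4, MeOH, 0 °C) to avoid epimerisation or conjugation, coming back to the route at 13.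

Step 12. Acylation of the hindered hydroxyl next to the gem-dimethyl carbon may be so slow that the activated β-hydroxy acid rearranges to the N-acylurea, dehydrates or self-condenses. Fallback (protected acid and mixed-anhydride activation): setting out from 17, silylation (TESCl, imidazole, DMF; then K2CO3, MeOH/H2O to free the carboxyl group) should give 3-methyl-3-[(triethylsilyl)oxy]butanoic acid F5. Yamaguchi esterification of 16 with it (2,4,6-trichlorobenzoyl chloride, Et3N, DMAP, toluene) should give the silyl-protected ester (2S,4aR,5R)-1,1,4a-trimethyl-6-methylidene-5-{[(2-oxo-2H-chromen-7-yl)oxy]methyl}-1,2,3,4,4a,5,6,7-octahydronaphthalen-2-yl 3-methyl-3-[(triethylsilyl)oxy]butanoate F6, and HF·pyridine comes back to the route at 18.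

**Further compounds**

F1 | step 8 | (5S,8E)-5-[(tert-butyldimethylsilyl)oxy]-4,4,8-trimethyl-10-methylidene-11-(trimethylsilyl)undec-8-en-2-ynal | O=CC#CC(C)(C)[C@@H](O[Si](C)(C)C(C)(C)C)CC/C(C)=C/C(=C)C[Si](C)(C)C
F2 | step 8 | (2S,4aR)-2-[(tert-butyldimethylsilyl)oxy]-1,1,4a-trimethyl-6-[(trimethylsilyl)methyl]-1,2,3,4,4a,7-hexahydronaphthalene-8-carbaldehyde | C[Si](C)(C)CC1=C[C@@]2(C)CC[C@H](O[Si](C)(C)C(C)(C)C)C(C)(C)C2=C(C=O)C1
F3 | step 9 | (2S,4aR,5R)-2-[(tert-butyldimethylsilyl)oxy]-5-(dimethoxymethyl)-1,1,4a-trimethyl-6-methylidene-1,2,3,4,4a,5,6,7-octahydronaphthalene | C=C1CC=C2C(C)(C)[C@@H](O[Si](C)(C)C(C)(C)C)CC[C@]2(C)[C@@H]1C(OC)OC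
F4 | step 9 | (2S,4aR,5R)-2-[(tert-butyldimethylsilyl)oxy]-1,1,4a-trimethyl-6-methylidene-1,2,3,4,4a,5,6,7-octahydronaphthalene-5-carbaldehyde | C=C1CC=C2C(C)(C)[C@@H](O[Si](C)(C)C(C)(C)C)CC[C@]2(C)[C@@H]1C=O
F5 | step 12 | 3-methyl-3-[(triethylsilyl)oxy]butanoic acid | CC(C)(CC(=O)O)O[Si](CC)(CC)CC
F6 | step 12 | (2S,4aR,5R)-1,1,4a-trimethyl-6-methylidene-5-{[(2-oxo-2H-chromen-7-yl)oxy]methyl}-1,2,3,4,4a,5,6,7-octahydronaphthalen-2-yl 3-methyl-3-[(triethylsilyl)oxy]butanoate | C=C1CC=C2C(C)(C)[C@@H](OC(=O)CC(C)(C)O[Si](CC)(CC)CC)CC[C@]2(C)[C@@H]1COc1ccc2ccc(=O)oc2c1
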